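The trap in the epsilon and gamma runs was to read the charge of starting material into the curve. At 90.0 min the epsilon run, with c(starting material) 0.35 M, held 11.3 % target. The gamma run, with 0.55 M, held 9.3 %, and each reading scatters by 1 percentage point. So I took both, in percent of charge, as one curve, pseudo-first-order in starting material. I carried it to the flask at 0.25 M, which has their c(reagent in the second phase), 0.250 M, and their volume ratio.

| flask | starting material | reagent in the second phase | remark | time | volume of the second phase over the first |
|---|---|---|---|---|---|
| epsilon | 0.35 M | 0.25 M | run made earlier |  |  |
| gamma | 0.55 M | 0.25 M | run made earlier |  |  |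
| flask | 0.25 M | 0.250 M |  | 2.0 h | 0.25 |

- epsilon (time / min: target / %, starting material / %): 8.00: 0.9, 97.8; 15.0: 0, 99.5; 25.0: 1.8, 98.6; 50.0: 4.8, 95.7; 90.0: 11.3, 87.4
- gamma (time / min: target / %, starting material / %): 20.0: 1.5, 96.3; 40.0: 4.0, 95.7; 60.0: 8.2, 93.6; 80.0: 7.6, 90.9; 90.0: 9.3, 90.0

(readings scatter by 1 percentage point)

- how much target there is at 2.0 h, in percent of the starting material charged
- the change that raises the amount of target at 2.0 h, in percent of the starting material charged most ("none" if none brings more than 2 percentage points) (birch / elm / none)
- amount of target at 2.0 h, in percent of the starting material charged, after elm

- birch: doubling the amount of reagent in the second phase, all else as stated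
- elm: doubling the transfer coefficient of the reagent in the second phase, all else as stated

I drew that curve. Its start was flat within the scatter: the epsilon run read 0.9 % and 0 % by 15.0 min. Then it rose straight. I averaged the two runs at two places:

early point: 4.40 % at 45.0 min

late point: 10.3 % at 90.0 min

slope s, as a fraction of the charge: 0.0787 h⁻¹

knee: 11.4 min

This knee is the delay, or induction period: the time at which the straight part of the target curve meets zero. The last readings showed no level within the scatter, and at 90.0 min the epsilon run still held 87.4 % of starting material and the gamma run 90.0 %. So I kept the line up to the asked time:

target in the flask at 2.0 h = s(t − delay) = 14.2 %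

I assumed that birch doubles the slope, though neither run varied the reagent. That gains 14 points. I assumed that elm halves the delay, which gains s × delay / 2:

gain by elm = 0.75 points, so target after elm = 15.0 %

That gain is less than the 2 points that counts, so I chose birch.

The forecast gave 17.5 %, above my 14.2 %, and 25 % after elm, above my 15.0 %, and it chose birch; its reading of the runs was: “This suggests the reagent slowly enters the first phase, then reacts there with the starting material, first order in each.”

The flask gave 14.7 %, with birch the best change and 16.6 % after elm.

    reagent in the reaction phase ⇌ reagent in the second phase, rate k1*([reagent in the reaction phase] - [reagent in the second phase]/K1) per volume of the first phase (partition coefficient = 1.10, kL = 0.354 h⁻¹)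
    starting material + reagent in the reaction phase → target (k = 0.812 M⁻¹ h⁻¹)
    reagent in the reaction phase + target → over-reacted product (k = 1.53 M⁻¹ h⁻¹)
    2 starting material → self-condensation product (k = 3.29 × 10⁻⁴ M⁻¹ h⁻¹)

The flask stood 0.50 points above my line. Elm gained 1.9 points against my 0.75 points, still less than 2 points. Birch gained 7.6 points, about half of what I had reckoned. The neighbouring flask had the same charges and was read at 50 min. The same slope and delay gave it 5.06 %, and it held 5.25 %.

The runs are calculated for an exercise; scatter was added.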